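# Proposed total synthesis of (3R,6'R)-7,8-didehydro-β,ε-caroten-3-ol (CNP0322200.1, crocoxanthin)

Carotenoid numbering is used throughout: ring A = C1–C6 with chain C7–C15, ring B = C1'–C6' with chain C7'–C15'.

## The problem

The target is a C40 carotenoid whose two cyclohexene rings are neither fused nor bridged. They sit at the ends of an eighteen-carbon chain with four methyl branches, eight E double bonds and the C7≡C8 triple bond, so the task is chain construction with control of geometry at every junction. There are only two stereocentres, the carbinol C3 (R) in ring A and the methine C6' (R) in ring B. They lie more than twenty bonds apart, cannot control each other, and must each arrive in an enantiopure building block. C6'–H is flanked by the ring alkene C4'=C5' and the chain alkene C7'=C8', so acid or strong base can move the ring double bond into conjugation or erase the centre; the polyene as a whole is sensitive to oxygen, light, acid and iodine. The alkyne hangs on C6, a ring carbon wedged between the gem-dimethyl carbon C1 and the methyl-bearing C5, so any bond formation at C6 itself is slow. Because the alkyne is rod-like, the 9Z isomer of a 7,8-didehydro chain is no less stable than 9E, so C9=C10 must be installed kinetically and kept away from equilibrating conditions, in particular from allylic ylides or cations spanning C9–C11. The enabling feature is that C7 is an exocyclic carbon on C6: as the CH2 of an allylic phenyl sulfone it is an unhindered stabilised nucleophile, and a sulfonyl group on C7 plus an oxygen on C8 are exactly the two leaving groups needed to turn a C7–C8 carbonyl addition into the triple bond.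

## Retrosynthesis

**Unmasking and the C11=C12 cut.** The C3 hydroxyl is carried as a silyl ether, so target 33 is traced to its tert-butyldimethylsilyl ether 32. The chain of 32 is cut at C11=C12 into the ring A C15 enynal 21 (aldehyde at C11) and the ring B C25 phosphonium bromide 30 (ylide 31, carbanion at C12). A central C15=C15' cut would need two different C20 polyenes. The same C11=C12 cut with reversed polarity would put the ylide on C11, where C9=C10 becomes part of an allylic ylide and can drift to 9Z. With the aldehyde on the ring A side, C9=C10 remains an ordinary enal double bond. The forward Wittig reaction must give 11E (or a mixture that relaxes thermally) without disturbing 9E, C6' or the silyl ether.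

**The ring B half.** Salt 30 goes back through alcohol 29 to the C25 polyenal 28. This is cut at C11'=C12' into the C15 phosphonium bromide 25 (ylide 27) and the symmetrical C10 dialdehyde 26, which supplies C12'–C15' and C15–C12 with two of the chain methyls. Salt 25 comes by allylic transposition from tertiary alcohol 24, the adduct of vinylmagnesium bromide 23 and (R)-α-ionone 22. The whole ring B half thus reduces to a purchased ketone that already carries C6' correctly; the forward steps need only avoid harsh acid or base at C6'.

**The alkyne as a double elimination.** Aldehyde 21 is the hydrolysis product of dimethyl acetal 20; an acetal survives carbanions, a non-acidic oxidation and one-electron reduction. The C7≡C8 bond of 20 is traced to enol phosphate 19, with the phenylsulfonyl group on C7 and the phosphate on C8. Compound 19 comes from β-keto sulfone 17 through enolate 18, and 17 from β-hydroxy sulfone 16 by oxidation. A base-induced double elimination of a derivative of 16 would be two steps shorter, but C11–H, the C9 methyl and the ring allylic hydrogens are all vinylogously acidified in the intermediate vinyl sulfone and could divert it toward a polyene. The reductive version is preferred because its outcome is fixed by where the two leaving groups sit. It must cope with a fully substituted, hindered enol carbon.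

**The key disconnection, C7–C8.** Hydroxy sulfone 16 is cut into the lithiated ring A allylic sulfone 15 (from sulfone 11) and the C5 enal 14. Cutting C6–C7 would require a metal-catalysed coupling at the most hindered ring carbon; cutting C8–C9 would need a ring A alkyne that is itself the problem. The C7–C8 cut puts the new bond on a primary exocyclic carbon and removes five chain carbons, the C9 methyl, the C9=C10 geometry and the C11 oxidation level at once. The forward step must react through C7 of the allylic anion and at the carbonyl carbon of the enal; the configurations at C7 and C8 do not matter.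

**The C5 enal.** Enal 14 is cut at its C=C bond into dimethoxyacetaldehyde 12 and the formyl-stabilised ylide 13; the stabilised ylide secures the E geometry that becomes 9E.

**The ring A sulfone.** Sulfone 11 comes from allylic bromide 9 and sodium benzenesulfinate 10; 9 from allylic alcohol 8, ester 7 and enol triflate 6, the exocyclic carbon C7 entering by carbonylation. Triflate 6 derives from silylated hydroxy ketone 4 through lithium enolate 5, and 4 from hydroxy ketone 3, diketone 2 and achiral ketoisophorone 1. C3 is set in two stages: an enzymatic C=C reduction fixes a methyl-bearing centre, that centre steers the hydride reduction that creates the carbinol, and it is then deliberately destroyed on enol triflate formation. Bromide 9 is a hindered, ionisable allylic halide and must be used promptly.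

## Roads not taken

**Alternative 1:** Still–Wittig chirality transfer to C6'. The cut is the C6'–C7' bond of ring B, traced to a C–O bond at the other end of an allyl system. The allylic alcohol A1 is converted to its tributylstannylmethyl ether A2; n-BuLi triggers tin–lithium exchange and a [2,3]-shift that forms C6'–C7' suprafacially and moves the alkene to C4'=C5', giving (R)-α-cyclogeraniol A3.

- Merits: the hindered bond next to the quaternary C1' is made intramolecularly, the ε-position of the alkene follows from the mechanism, and the configuration comes from a carbinol centre that asymmetric ketone reduction can set. This is independent of any supply of enantiopure α-ionone.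
- Weak points: it addresses the easier of the two problems and leaves C7≡C8 unsolved. A3 must be oxidised to aldehyde A4, whose α-hydrogen is prone to epimerisation and to slipping into the conjugated β-isomer, and then chain-extended by four carbons merely to reach the level of 22. It also uses stoichiometric tin.
- Comparison: if enantiopure 22 were unavailable, this road would control C6' better than a resolution. The chosen plan sets against it a purchased building block and no steps at all for C6'. The two are compatible; Alternative 1 could feed the chosen route but would lengthen it by five to six steps.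

**Alternative 2:** Ramberg–Bäcklund extrusion at C15=C15'. The cut is the central double bond. The unsymmetrical bis-allylic sulfone A5, joining C15 and C15' through sulfur, would be halogenated and contracted (CBr2F2, KOH on Al2O3) with loss of SO2 to the silyl ether A6, which is identical with 32.

- Merits: a C20 + C20 union is the most convergent possible, the central triene appears last, and no phosphorus reagent is needed at the union.
- Weak points: the two halves differ, so two separate C20 polyenyl partners must be made and joined through sulfur. The ring A half still needs a solution for C6–C7≡C8, so this is an assembly tactic and not an answer to the alkyne. The α-sulfonyl carbanions are delocalised into both tetraene arms under strongly basic conditions, inviting geometric scrambling (including C9=C10) and proton shifts toward C6'. The new central bond is expected as an E/Z mixture, and the equilibration used to correct it is what drives C9 toward Z.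
- Comparison: Alternative 2 is better in convergence and would shorten the longest linear sequence. The chosen plan sets against it a Wittig union at C11=C12 that leaves C9=C10 alone and draws the chain centre from the commercial dialdehyde 26.

**Alternative 3:** Sonogashira coupling at C6–C7. The cut is the ring-to-alkyne bond. Enol triflate 6 and the terminal enynol A7 are coupled (Pd(PPh3)4, CuI, amine base) to the C15 enynol A8, which one allylic oxidation would convert into 21.

- Merits: it is direct, since the alkyne is bought and not made, and it reaches the C15 stage in two steps from 6 against nine in the chosen plan. The reaction type is established for hindered cyclohexenyl triflates.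
- Weak points: coupling at a fully substituted vinyl–palladium centre flanked by a quaternary carbon is slow, so copper-mediated homocoupling of A7 competes. The 9E geometry depends entirely on the geometric purity of A7.
- Comparison: on step count Alternative 3 is clearly better, and this is stated plainly. The chosen plan sets against it a C–C bond formed at the unhindered C7 without a precious-metal step at the congested centre, and a C9=C10 geometry set by a stabilised-ylide olefination. Because of its brevity, Alternative 3 is held as the fallback for the alkyne-forming sequence.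

Key step: step 10

Assumption: (R)-(+)-α-ionone 22 is bought as the single enantiomer (it is offered by fine-chemical suppliers; racemate would otherwise be resolved classically before use), and dimethoxyacetaldehyde 12 is taken from its commercial aqueous solution by extraction and drying.

## Route

Step 1
Reactants: 1 ketoisophorone (2,6,6-trimethylcyclohex-2-ene-1,4-dione)
Product: 2 (6R)-2,2,6-trimethylcyclohexane-1,4-dione
Conditions: baker's yeast (Saccharomyces cerevisiae), sucrose, H2O, 30 °C
Reagents that add atoms: none
Why: Biocatalytic ene-reduction of the enedione C=C bond; the yeast enzymes add hydride and proton to one face and should set the methyl-bearing centre as R, the established fermentative entry to this ring.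

Step 2
Reactants: 2 (6R)-2,2,6-trimethylcyclohexane-1,4-dione
Product: 3 (4R,6R)-4-hydroxy-2,2,6-trimethylcyclohexanone
Conditions: LiBH(s-Bu)3, THF, −78 °C; then aq. NaOH, H2O2, 0 °C
Reagents that add atoms: none
Why: Chemo- and diastereoselective hydride reduction; the C1 carbonyl is shielded by the quaternary C2 and by C6, and the bulky borohydride attacks the C4 carbonyl equatorially because the axial C2 methyl blocks the axial path (as in 3,3,5-trimethylcyclohexanone), which should give the axial 4R alcohol trans to the C6 methyl. This is the future C3 centre, set by substrate control from C6.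

Step 3
Reactants: 3 (4R,6R)-4-hydroxy-2,2,6-trimethylcyclohexanone
Product: 4 (4R,6R)-4-(tert-butyldimethylsilyloxy)-2,2,6-trimethylcyclohexanone
Conditions: TBSCl, imidazole, DMF, rt
Reagents that add atoms: tert-butyldimethylsilyl chloride, CC(C)(C)[Si](C)(C)Cl
Why: Standard silylation of a secondary alcohol; the TBS ether should survive amide bases, i-Bu2AlH, organolithium, NaH and SmI2 and is removed only at the end.

Step 4
Reactants: 4 (4R,6R)-4-(tert-butyldimethylsilyloxy)-2,2,6-trimethylcyclohexanone
Product: 6 (4R)-4-(tert-butyldimethylsilyloxy)-2,6,6-trimethylcyclohex-1-en-1-yl trifluoromethanesulfonate, via lithium enolate 5 (not isolated)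
Conditions: LiN(i-Pr)2, THF, −78 °C; then PhNTf2, −78 °C to rt; aq. NH4Cl
Reagents that add atoms: N-phenylbis(trifluoromethanesulfonimide), O=S(=O)(N(c1ccccc1)S(=O)(=O)C(F)(F)F)C(F)(F)F
Why: Enolisation can occur only toward C6 because C2 is quaternary, and O-triflation of the lithium enolate is the standard route to hindered cyclohexenyl triflates. The C6 centre is erased as planned; C4 is untouched.

Step 5
Reactants: 6 (4R)-4-(tert-butyldimethylsilyloxy)-2,6,6-trimethylcyclohex-1-en-1-yl trifluoromethanesulfonate
Product: 7 methyl (4R)-4-(tert-butyldimethylsilyloxy)-2,6,6-trimethylcyclohex-1-ene-1-carboxylate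
Conditions: CO (1 atm), Pd(OAc)2 (cat.), PPh3, Et3N, MeOH, DMF, 60 °C
Reagents that add atoms: carbon monoxide, [C-]#[O+]; methanol, CO
Why: Palladium-catalysed methoxycarbonylation of an enol triflate; zerovalent palladium formed in situ inserts into the C–O bond, CO insertion gives the acyl complex and methanolysis releases the ester. The carbon introduced is C7.

Step 6
Reactants: 7 methyl (4R)-4-(tert-butyldimethylsilyloxy)-2,6,6-trimethylcyclohex-1-ene-1-carboxylate
Product: 8 [(4R)-4-(tert-butyldimethylsilyloxy)-2,6,6-trimethylcyclohex-1-en-1-yl]methanol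
Conditions: i-Bu2AlH, CH2Cl2, −78 to 0 °C; aq. potassium sodium tartrate
Reagents that add atoms: none
Why: Hydride reduction of the unsaturated ester to the allylic alcohol; conjugate reduction is not expected because the β-carbon is fully substituted.

Step 7
Reactants: 8 [(4R)-4-(tert-butyldimethylsilyloxy)-2,6,6-trimethylcyclohex-1-en-1-yl]methanol
Product: 9 {[(1R)-4-(bromomethyl)-3,5,5-trimethylcyclohex-3-en-1-yl]oxy}(tert-butyl)dimethylsilane
Conditions: CBr4, PPh3, CH2Cl2, 0 °C
Reagents that add atoms: carbon tetrabromide, BrC(Br)(Br)Br
Why: Appel bromination converts the primary allylic alcohol to the bromide under neutral conditions that spare the silyl ether; the bromide is used at once.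

Step 8
Reactants: 9 {[(1R)-4-(bromomethyl)-3,5,5-trimethylcyclohex-3-en-1-yl]oxy}(tert-butyl)dimethylsilane; 10 sodium benzenesulfinate
Product: 11 tert-butyldimethyl({(1R)-3,5,5-trimethyl-4-[(phenylsulfonyl)methyl]cyclohex-3-en-1-yl}oxy)silane
Conditions: DMF, rt
Reagents that add atoms: none
Why: SN2 displacement of the primary allylic bromide by the sulfur of the sulfinate (S-alkylation is favoured in DMF); the fully substituted γ-carbon disfavours allylic transposition.

Step 9
Reactants: 12 dimethoxyacetaldehyde; 13 2-(triphenylphosphoranylidene)propanal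
Product: 14 (2E)-4,4-dimethoxy-2-methylbut-2-enal
Conditions: toluene, 80 °C
Reagents that add atoms: none
Why: Wittig olefination with a formyl-stabilised ylide, which is E-selective and should react with the electron-poor dialkoxy aldehyde much faster than with the enal formed. This fixes the future C9=C10 geometry.

Step 10
Reactants: 11 tert-butyldimethyl({(1R)-3,5,5-trimethyl-4-[(phenylsulfonyl)methyl]cyclohex-3-en-1-yl}oxy)silane; 14 (2E)-4,4-dimethoxy-2-methylbut-2-enal
Product: 16 (3E)-1-[(4R)-4-(tert-butyldimethylsilyloxy)-2,6,6-trimethylcyclohex-1-en-1-yl]-5,5-dimethoxy-3-methyl-1-(phenylsulfonyl)pent-3-en-2-ol (mixture at C7 and C8), via lithiated sulfone 15 (not isolated)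
Conditions: n-BuLi, THF, −78 °C; then 14, −78 °C; AcOH quench at −78 °C
Reagents that add atoms: none
Why: n-BuLi removes the C7 proton of 11, acidified by the sulfonyl group and the C5=C6 alkene, to give the lithiated allylic sulfone 15, which adds through C7 to the aldehyde carbonyl of 14 and forms the C7–C8 bond; cold protonation of the lithium alkoxide gives 16. The closest known reaction type is the carbonyl-addition stage of the Julia–Lythgoe sequence, in particular additions of cyclogeranyl-type allylic sulfone carbanions to α-methyl enals in retinoid chemistry. No ring is closed. Two stereocentres (C7 and C8) form without control, which is acceptable because both become sp carbons in step 13. The step needs α- and not γ-attack of the allyl anion and 1,2- and not 1,4-addition to the enal: the γ-terminus C5 is a fully substituted ring carbon, the charge sits next to sulfur, and a lithium counter-ion in THF at −78 °C favours attack at the carbonyl, whose β-carbon is further shielded by the acetal. The C9=C10 geometry of 14 is not involved. Because a hindered β-alkoxy sulfone can revert on warming, the mixture is quenched with acetic acid at −78 °C.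

Step 11
Reactants: 16 (3E)-1-[(4R)-4-(tert-butyldimethylsilyloxy)-2,6,6-trimethylcyclohex-1-en-1-yl]-5,5-dimethoxy-3-methyl-1-(phenylsulfonyl)pent-3-en-2-ol
Product: 17 (3E)-1-[(4R)-4-(tert-butyldimethylsilyloxy)-2,6,6-trimethylcyclohex-1-en-1-yl]-5,5-dimethoxy-3-methyl-1-(phenylsulfonyl)pent-3-en-2-one
Conditions: Dess–Martin periodinane, NaHCO3, CH2Cl2, 0 °C to rt
Reagents that add atoms: none
Why: Dess–Martin oxidation of the secondary allylic alcohol under buffered, non-basic conditions should avoid retro-addition of the β-hydroxy sulfone and spare acetal and silyl ether. The C8 centre disappears.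

Step 12
Reactants: 17 (3E)-1-[(4R)-4-(tert-butyldimethylsilyloxy)-2,6,6-trimethylcyclohex-1-en-1-yl]-5,5-dimethoxy-3-methyl-1-(phenylsulfonyl)pent-3-en-2-one
Product: 19 diethyl (3E)-1-[(4R)-4-(tert-butyldimethylsilyloxy)-2,6,6-trimethylcyclohex-1-en-1-yl]-5,5-dimethoxy-3-methyl-1-(phenylsulfonyl)penta-1,3-dien-2-yl phosphate, via sodium enolate 18 (not isolated)
Conditions: NaH, THF, 0 °C; then ClP(O)(OEt)2, 0 °C to rt
Reagents that add atoms: diethyl chlorophosphate, CCOP(=O)(Cl)OCC
Why: The C7 proton between sulfonyl and carbonyl is removed by NaH and the hard chlorophosphate reacts at oxygen (enol phosphate formation as in the Lythgoe alkyne synthesis). The C7 centre disappears and the enol geometry is irrelevant.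

Step 13
Reactants: 19 diethyl (3E)-1-[(4R)-4-(tert-butyldimethylsilyloxy)-2,6,6-trimethylcyclohex-1-en-1-yl]-5,5-dimethoxy-3-methyl-1-(phenylsulfonyl)penta-1,3-dien-2-yl phosphate
Product: 20 tert-butyl({(1R)-4-[(3E)-5,5-dimethoxy-3-methylpent-3-en-1-yn-1-yl]-3,5,5-trimethylcyclohex-3-en-1-yl}oxy)dimethylsilane
Conditions: SmI2, HMPA, THF, −20 °C to rt
Reagents that add atoms: none
Why: Reductive elimination of a β-phosphoryloxy vinyl sulfone (Lythgoe-type alkyne synthesis with SmI2 as the electron source): electron transfer expels benzenesulfinate from C7, a second electron gives the vinyl anion, and loss of phosphate from C8 forms C7≡C8. No base is present, so the acidic C11–H, C9-methyl and ring allylic hydrogens cannot divert the elimination.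

Step 14
Reactants: 20 tert-butyl({(1R)-4-[(3E)-5,5-dimethoxy-3-methylpent-3-en-1-yn-1-yl]-3,5,5-trimethylcyclohex-3-en-1-yl}oxy)dimethylsilane
Product: 21 (2E)-5-[(4R)-4-(tert-butyldimethylsilyloxy)-2,6,6-trimethylcyclohex-1-en-1-yl]-3-methylpent-2-en-4-ynal
Conditions: p-TsOH·H2O (cat.), acetone/H2O, 0 °C
Reagents that add atoms: water, O
Why: Acid-catalysed hydrolysis of an allylic dimethyl acetal is fast at 0 °C, where the secondary TBS ether and the C9=C10 geometry should hold.

Step 15
Reactants: 22 (R)-α-ionone, (3E)-4-[(1R)-2,6,6-trimethylcyclohex-2-en-1-yl]but-3-en-2-one; 23 vinylmagnesium bromide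
Product: 24 (1E)-3-methyl-1-[(1R)-2,6,6-trimethylcyclohex-2-en-1-yl]penta-1,4-dien-3-ol (both carbinol epimers)
Conditions: THF, −20 to 0 °C; aq. NH4Cl
Reagents that add atoms: none
Why: Grignard 1,2-addition to the methyl ketone, the classical vinyl-ionol synthesis; the new carbinol centre is uncontrolled and is lost in step 16, and C6' should be untouched because addition outruns γ-deprotonation.

Step 16
Reactants: 24 (1E)-3-methyl-1-[(1R)-2,6,6-trimethylcyclohex-2-en-1-yl]penta-1,4-dien-3-ol
Product: 25 {(2E,4E)-3-methyl-5-[(1R)-2,6,6-trimethylcyclohex-2-en-1-yl]penta-2,4-dien-1-yl}triphenylphosphonium bromide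
Conditions: PPh3·HBr, MeOH, rt
Reagents that add atoms: triphenylphosphine hydrobromide, [Br-].c1ccc(cc1)[PH+](c1ccccc1)c1ccccc1
Why: Ionisation of the tertiary bis-allylic alcohol and capture of the pentadienyl cation by PPh3 at the primary terminus (allylic transposition) gives the conjugated dienyl salt, the standard C15 Wittig salt preparation; crystallisation should remove any Z isomer at the trisubstituted bond.

Step 17
Reactants: 25 {(2E,4E)-3-methyl-5-[(1R)-2,6,6-trimethylcyclohex-2-en-1-yl]penta-2,4-dien-1-yl}triphenylphosphonium bromide; 26 (2E,4E,6E)-2,7-dimethylocta-2,4,6-trienedial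
Product: 28 (2E,4E,6E,8E,10E,12E)-2,7,11-trimethyl-13-[(1R)-2,6,6-trimethylcyclohex-2-en-1-yl]trideca-2,4,6,8,10,12-hexaenal, via C15 ylide 27 (not isolated)
Conditions: NaOMe, CH2Cl2/MeOH, 0 °C to rt, 26 in excess, salt added slowly; then heptane, 80 °C, dark
Reagents that add atoms: none
Why: Wittig olefination of the allylic ylide with one formyl group of the symmetrical dialdehyde, used in excess with inverse addition to suppress double condensation; the new C11'=C12' bond forms as an E/Z mixture that thermal equilibration should convert to E.

Step 18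
Reactants: 28 (2E,4E,6E,8E,10E,12E)-2,7,11-trimethyl-13-[(1R)-2,6,6-trimethylcyclohex-2-en-1-yl]trideca-2,4,6,8,10,12-hexaenal
Product: 29 (2E,4E,6E,8E,10E,12E)-2,7,11-trimethyl-13-[(1R)-2,6,6-trimethylcyclohex-2-en-1-yl]trideca-2,4,6,8,10,12-hexaen-1-ol
Conditions: NaBH4, EtOH/THF, 0 °C
Reagents that add atoms: none
Why: Chemoselective 1,2-reduction of the polyenal to the primary allylic alcohol by borohydride.

Step 19
Reactants: 29 (2E,4E,6E,8E,10E,12E)-2,7,11-trimethyl-13-[(1R)-2,6,6-trimethylcyclohex-2-en-1-yl]trideca-2,4,6,8,10,12-hexaen-1-ol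
Product: 30 {(2E,4E,6E,8E,10E,12E)-2,7,11-trimethyl-13-[(1R)-2,6,6-trimethylcyclohex-2-en-1-yl]trideca-2,4,6,8,10,12-hexaen-1-yl}triphenylphosphonium bromide
Conditions: PPh3·HBr, MeOH/CH2Cl2, 0 °C to rt, dark
Reagents that add atoms: triphenylphosphine hydrobromide, [Br-].c1ccc(cc1)[PH+](c1ccccc1)c1ccccc1
Why: Phosphonium salt formation from a polyenyl allylic alcohol, as in the conversion of retinol to its Wittig salt; the phosphine captures the delocalised cation at the primary terminus, which keeps the full conjugation.

Step 20
Reactants: 30 {(2E,4E,6E,8E,10E,12E)-2,7,11-trimethyl-13-[(1R)-2,6,6-trimethylcyclohex-2-en-1-yl]trideca-2,4,6,8,10,12-hexaen-1-yl}triphenylphosphonium bromide; 21 (2E)-5-[(4R)-4-(tert-butyldimethylsilyloxy)-2,6,6-trimethylcyclohex-1-en-1-yl]-3-methylpent-2-en-4-ynal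
Product: 32 (3R,6'R)-3-(tert-butyldimethylsilyloxy)-7,8-didehydro-β,ε-carotene, via C25 ylide 31 (not isolated)
Conditions: NaN(SiMe3)2, THF, −78 to 0 °C; then 21, −78 °C to rt, dark; then heptane, 60 °C, dark
Reagents that add atoms: none
Why: Wittig olefination forming C11=C12; the ylide is preformed so that enal 21 meets no free base, and because the ylide carbon is C12 the C9=C10 bond never becomes part of an allylic ylide. Any hindered 11Z isomer should relax to E on gentle warming, conditions under which 9E is expected to persist.

Step 21
Reactants: 32 (3R,6'R)-3-(tert-butyldimethylsilyloxy)-7,8-didehydro-β,ε-carotene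
Product: 33 (3R,6'R)-7,8-didehydro-β,ε-caroten-3-ol (target)
Conditions: Bu4NF, THF, 0 °C to rt, dark, argon
Reagents that add atoms: none
Why: Fluoride cleavage of the secondary silyl ether under non-acidic conditions that leave the polyene, the alkyne and both stereocentres untouched.

## Compound list

1 | ketoisophorone (2,6,6-trimethylcyclohex-2-ene-1,4-dione) | CC1=CC(=O)CC(C)(C)C1=O | starting material
2 | (6R)-2,2,6-trimethylcyclohexane-1,4-dione | C[C@@H]1CC(=O)CC(C)(C)C1=O | intermediate
3 | (4R,6R)-4-hydroxy-2,2,6-trimethylcyclohexanone (hydroxyl trans to the C6 methyl) | C[C@@H]1C[C@@H](O)CC(C)(C)C1=O | intermediate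
4 | (4R,6R)-4-(tert-butyldimethylsilyloxy)-2,2,6-trimethylcyclohexanone | C[C@@H]1C[C@@H](O[Si](C)(C)C(C)(C)C)CC(C)(C)C1=O | intermediate
5 | lithium (4R)-4-(tert-butyldimethylsilyloxy)-2,6,6-trimethylcyclohex-1-en-1-olate | [Li]OC1=C(C)C[C@@H](O[Si](C)(C)C(C)(C)C)CC1(C)C | intermediate
6 | (4R)-4-(tert-butyldimethylsilyloxy)-2,6,6-trimethylcyclohex-1-en-1-yl trifluoromethanesulfonate | O=S(=O)(OC1=C(C)C[C@@H](O[Si](C)(C)C(C)(C)C)CC1(C)C)C(F)(F)F | intermediate
7 | methyl (4R)-4-(tert-butyldimethylsilyloxy)-2,6,6-trimethylcyclohex-1-ene-1-carboxylate | COC(=O)C1=C(C)C[C@@H](O[Si](C)(C)C(C)(C)C)CC1(C)C | intermediate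
8 | [(4R)-4-(tert-butyldimethylsilyloxy)-2,6,6-trimethylcyclohex-1-en-1-yl]methanol | OCC1=C(C)C[C@@H](O[Si](C)(C)C(C)(C)C)CC1(C)C | intermediate
9 | {[(1R)-4-(bromomethyl)-3,5,5-trimethylcyclohex-3-en-1-yl]oxy}(tert-butyl)dimethylsilane | BrCC1=C(C)C[C@@H](O[Si](C)(C)C(C)(C)C)CC1(C)C | intermediate
10 | sodium benzenesulfinate | [Na+].[O-]S(=O)c1ccccc1 | starting material
11 | tert-butyldimethyl({(1R)-3,5,5-trimethyl-4-[(phenylsulfonyl)methyl]cyclohex-3-en-1-yl}oxy)silane (ring A allylic sulfone) | O=S(=O)(CC1=C(C)C[C@@H](O[Si](C)(C)C(C)(C)C)CC1(C)C)c1ccccc1 | intermediate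
12 | dimethoxyacetaldehyde | COC(OC)C=O | starting material
13 | 2-(triphenylphosphoranylidene)propanal | CC(C=O)=P(c1ccccc1)(c1ccccc1)c1ccccc1 | starting material
14 | (2E)-4,4-dimethoxy-2-methylbut-2-enal | O=C/C(C)=C/C(OC)OC | intermediate
15 | α-lithio derivative of sulfone 11 (lithium on C7) | [Li]C(C1=C(C)C[C@@H](O[Si](C)(C)C(C)(C)C)CC1(C)C)S(=O)(=O)c1ccccc1 | intermediate
16 | (3E)-1-[(4R)-4-(tert-butyldimethylsilyloxy)-2,6,6-trimethylcyclohex-1-en-1-yl]-5,5-dimethoxy-3-methyl-1-(phenylsulfonyl)pent-3-en-2-ol (mixture at C7 and C8) | COC(OC)/C=C(\C)C(O)C(S(=O)(=O)c1ccccc1)C1=C(C)C[C@@H](O[Si](C)(C)C(C)(C)C)CC1(C)C | intermediate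
17 | (3E)-1-[(4R)-4-(tert-butyldimethylsilyloxy)-2,6,6-trimethylcyclohex-1-en-1-yl]-5,5-dimethoxy-3-methyl-1-(phenylsulfonyl)pent-3-en-2-one | COC(OC)/C=C(\C)C(=O)C(S(=O)(=O)c1ccccc1)C1=C(C)C[C@@H](O[Si](C)(C)C(C)(C)C)CC1(C)C | intermediate
18 | sodium enolate of keto sulfone 17 | [Na+].COC(OC)/C=C(\C)C([O-])=C(S(=O)(=O)c1ccccc1)C1=C(C)C[C@@H](O[Si](C)(C)C(C)(C)C)CC1(C)C | intermediate
19 | diethyl (3E)-1-[(4R)-4-(tert-butyldimethylsilyloxy)-2,6,6-trimethylcyclohex-1-en-1-yl]-5,5-dimethoxy-3-methyl-1-(phenylsulfonyl)penta-1,3-dien-2-yl phosphate (enol geometry undefined) | COC(OC)/C=C(\C)C(OP(=O)(OCC)OCC)=C(S(=O)(=O)c1ccccc1)C1=C(C)C[C@@H](O[Si](C)(C)C(C)(C)C)CC1(C)C | intermediate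
20 | tert-butyl({(1R)-4-[(3E)-5,5-dimethoxy-3-methylpent-3-en-1-yn-1-yl]-3,5,5-trimethylcyclohex-3-en-1-yl}oxy)dimethylsilane | COC(OC)/C=C(\C)C#CC1=C(C)C[C@@H](O[Si](C)(C)C(C)(C)C)CC1(C)C | intermediate
21 | (2E)-5-[(4R)-4-(tert-butyldimethylsilyloxy)-2,6,6-trimethylcyclohex-1-en-1-yl]-3-methylpent-2-en-4-ynal (ring A C15 enynal) | O=C/C=C(\C)C#CC1=C(C)C[C@@H](O[Si](C)(C)C(C)(C)C)CC1(C)C | intermediate
22 | (R)-α-ionone, (3E)-4-[(1R)-2,6,6-trimethylcyclohex-2-en-1-yl]but-3-en-2-one | CC1=CCCC(C)(C)[C@H]1/C=C/C(C)=O | starting material
23 | vinylmagnesium bromide | C=C[Mg]Br | starting material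
24 | (1E)-3-methyl-1-[(1R)-2,6,6-trimethylcyclohex-2-en-1-yl]penta-1,4-dien-3-ol (carbinol epimers) | CC1=CCCC(C)(C)[C@H]1/C=C/C(C)(O)C=C | intermediate
25 | {(2E,4E)-3-methyl-5-[(1R)-2,6,6-trimethylcyclohex-2-en-1-yl]penta-2,4-dien-1-yl}triphenylphosphonium bromide | CC1=CCCC(C)(C)[C@H]1/C=C/C(C)=C/C[P+](c1ccccc1)(c1ccccc1)c1ccccc1.[Br-] | intermediate
26 | (2E,4E,6E)-2,7-dimethylocta-2,4,6-trienedial | O=C/C(C)=C/C=C/C=C(\C)C=O | starting material
27 | ylide of salt 25 | CC1=CCCC(C)(C)[C@H]1/C=C/C(C)=C/C=P(c1ccccc1)(c1ccccc1)c1ccccc1 | intermediate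
28 | (2E,4E,6E,8E,10E,12E)-2,7,11-trimethyl-13-[(1R)-2,6,6-trimethylcyclohex-2-en-1-yl]trideca-2,4,6,8,10,12-hexaenal (ring B C25 aldehyde) | CC1=CCCC(C)(C)[C@H]1/C=C/C(C)=C/C=C/C(C)=C/C=C/C=C(\C)C=O | intermediate
29 | (2E,4E,6E,8E,10E,12E)-2,7,11-trimethyl-13-[(1R)-2,6,6-trimethylcyclohex-2-en-1-yl]trideca-2,4,6,8,10,12-hexaen-1-ol | CC1=CCCC(C)(C)[C@H]1/C=C/C(C)=C/C=C/C(C)=C/C=C/C=C(\C)CO | intermediate
30 | {(2E,4E,6E,8E,10E,12E)-2,7,11-trimethyl-13-[(1R)-2,6,6-trimethylcyclohex-2-en-1-yl]trideca-2,4,6,8,10,12-hexaen-1-yl}triphenylphosphonium bromide | CC1=CCCC(C)(C)[C@H]1/C=C/C(C)=C/C=C/C(C)=C/C=C/C=C(\C)C[P+](c1ccccc1)(c1ccccc1)c1ccccc1.[Br-] | intermediate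
31 | ylide of salt 30 | CC1=CCCC(C)(C)[C@H]1/C=C/C(C)=C/C=C/C(C)=C/C=C/C=C(\C)C=P(c1ccccc1)(c1ccccc1)c1ccccc1 | intermediate
32 | (3R,6'R)-3-(tert-butyldimethylsilyloxy)-7,8-didehydro-β,ε-carotene | CC1=CCCC(C)(C)[C@H]1/C=C/C(C)=C/C=C/C(C)=C/C=C/C=C(C)/C=C/C=C(\C)C#CC1=C(C)C[C@@H](O[Si](C)(C)C(C)(C)C)CC1(C)C | intermediate
33 | (3R,6'R)-7,8-didehydro-β,ε-caroten-3-ol | CC1=CCCC(C)(C)[C@H]1/C=C/C(C)=C/C=C/C(C)=C/C=C/C=C(C)/C=C/C=C(\C)C#CC1=C(C)C[C@@H](O)CC1(C)C | target

## Step count and least certain steps

Total: 21 steps. Longest linear sequence: 15 steps (steps 1–8, 10–14, 20 and 21).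

**Step 10 (key step).** The most likely failure is reversal of the addition: the hindered lithium β-alkoxy sulfone can fragment back to 15 and 14 before it is protonated. Alternatively, 15 may act as a base toward the γ-hydrogen of 14 (the acetal C–H) and not as a nucleophile, so that 11 is simply recovered. The fallback sets out from 11 and comes back at 17. The same C7–C8 bond is made by acylation instead of aldehyde addition. Dimethoxyacetaldehyde 12 is condensed with methyl 2-(triphenylphosphoranylidene)propanoate (COC(=O)C(C)=P(c1ccccc1)(c1ccccc1)c1ccccc1) to give methyl (2E)-4,4-dimethoxy-2-methylbut-2-enoate F1. Carbanion 15, with a second equivalent of amide base present to absorb the acidic product, is acylated with F1 to give keto sulfone 17 directly. Deprotonation of the product makes the bond formation irreversible, and step 11 is no longer needed.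

**Step 13 (with step 12).** The hindered, fully substituted enol carbon may phosphorylate slowly. In the reduction, electron transfer may stop after loss of only one leaving group, go on to reduce the enyne, or allow rotation about C9=C10 in the delocalised radical anion and so erode 9E. The fallback sets out from 6 and comes back at 21. It is a Sonogashira coupling of triflate 6 with (E)-3-methylpent-2-en-4-yn-1-ol A7 (Pd(PPh3)4, CuI, i-Pr2NH, DMF), giving (2E)-5-[(4R)-4-(tert-butyldimethylsilyloxy)-2,6,6-trimethylcyclohex-1-en-1-yl]-3-methylpent-2-en-4-yn-1-ol F2. Allylic oxidation with MnO2 in CH2Cl2 then gives 21. The alkyne is bought and not made, and the 9E geometry comes from the enynol.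

**Step 20.** The new C11=C12 bond may form with a large 11Z share, and the warming used to correct it may begin to move C9=C10 toward Z. The long delocalised ylide 31 may also be slow to react. Upstream, the polyenyl cation of step 19 may lose C6'–H and give a retro-polyene instead of salt 30. The fallback sets out from 21 and 28 and comes back at 32; it also bypasses steps 18 and 19. The polarity of the Wittig union is reversed. Aldehyde 21 is reduced with NaBH4 to the enynol F2. F2 is converted with CBr4 and PPh3 into {[(1R)-4-[(3E)-5-bromo-3-methylpent-3-en-1-yn-1-yl]-3,5,5-trimethylcyclohex-3-en-1-yl]oxy}(tert-butyl)dimethylsilane F3, and tributylphosphine turns this into {(2E)-5-[(4R)-4-(tert-butyldimethylsilyloxy)-2,6,6-trimethylcyclohex-1-en-1-yl]-3-methylpent-2-en-4-yn-1-yl}tributylphosphonium bromide F4. Deprotonation of F4 with NaOMe and condensation with polyenal 28 gives 32. Trialkylphosphonium allylic ylides favour the E alkene, which should remove the need for thermal correction. The cost is that C9=C10 passes through an allylic ylide.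

**Step 5.** Carbonylative turnover may be slow at the fully substituted vinyl–palladium centre next to the quaternary carbon, so that triflate hydrolysis back to 4 or simple reduction competes. The fallback sets out from 4 and comes back at 8, replacing steps 4–6. It is a Shapiro reaction. Ketone 4 is condensed with 2,4,6-triisopropylbenzenesulfonyl hydrazide to give N'-[(4R,6R)-4-(tert-butyldimethylsilyloxy)-2,2,6-trimethylcyclohexylidene]-2,4,6-triisopropylbenzenesulfonohydrazide F5. Two equivalents of n-BuLi generate [(4R)-4-(tert-butyldimethylsilyloxy)-2,6,6-trimethylcyclohex-1-en-1-yl]lithium F6, which is trapped with formaldehyde to give 8. Deprotonation is possible only on the C6 side, so the alkene position is the same as in 6.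

## Further compounds

F1 | step 10 | methyl (2E)-4,4-dimethoxy-2-methylbut-2-enoate | COC(=O)/C(C)=C/C(OC)OC
F2 | step 13 | (2E)-5-[(4R)-4-(tert-butyldimethylsilyloxy)-2,6,6-trimethylcyclohex-1-en-1-yl]-3-methylpent-2-en-4-yn-1-ol | OC/C=C(\C)C#CC1=C(C)C[C@@H](O[Si](C)(C)C(C)(C)C)CC1(C)C
F3 | step 20 | {[(1R)-4-[(3E)-5-bromo-3-methylpent-3-en-1-yn-1-yl]-3,5,5-trimethylcyclohex-3-en-1-yl]oxy}(tert-butyl)dimethylsilane | BrC/C=C(\C)C#CC1=C(C)C[C@@H](O[Si](C)(C)C(C)(C)C)CC1(C)C
F4 | step 20 | {(2E)-5-[(4R)-4-(tert-butyldimethylsilyloxy)-2,6,6-trimethylcyclohex-1-en-1-yl]-3-methylpent-2-en-4-yn-1-yl}tributylphosphonium bromide | CCCC[P+](CCCC)(CCCC)C/C=C(\C)C#CC1=C(C)C[C@@H](O[Si](C)(C)C(C)(C)C)CC1(C)C.[Br-]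
F5 | step 5 | N'-[(4R,6R)-4-(tert-butyldimethylsilyloxy)-2,2,6-trimethylcyclohexylidene]-2,4,6-triisopropylbenzenesulfonohydrazide | C[C@@H]1C[C@@H](O[Si](C)(C)C(C)(C)C)CC(C)(C)C1=NNS(=O)(=O)c1c(C(C)C)cc(C(C)C)cc1C(C)C
F6 | step 5 | [(4R)-4-(tert-butyldimethylsilyloxy)-2,6,6-trimethylcyclohex-1-en-1-yl]lithium | [Li]C1=C(C)C[C@@H](O[Si](C)(C)C(C)(C)C)CC1(C)C
A1 | alternative 1 | (1S)-2,4,4-trimethylcyclohex-2-en-1-ol | CC1=CC(C)(C)CC[C@@H]1O
A2 | alternative 1 | tributyl({[(1S)-2,4,4-trimethylcyclohex-2-en-1-yl]oxy}methyl)stannane | CC1=CC(C)(C)CC[C@@H]1OC[Sn](CCCC)(CCCC)CCCC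
A3 | alternative 1 | (R)-α-cyclogeraniol, [(1R)-2,6,6-trimethylcyclohex-2-en-1-yl]methanol | CC1=CCCC(C)(C)[C@H]1CO
A4 | alternative 1 | (R)-α-cyclocitral, (1R)-2,6,6-trimethylcyclohex-2-ene-1-carbaldehyde | CC1=CCCC(C)(C)[C@H]1C=O
A5 | alternative 2 | bis-allylic sulfone joining C15 and C15' of the two C20 halves (silyl ether) | CC1=CCCC(C)(C)[C@H]1/C=C/C(C)=C/C=C/C(C)=C/CS(=O)(=O)C/C=C(C)/C=C/C=C(\C)C#CC1=C(C)C[C@@H](O[Si](C)(C)C(C)(C)C)CC1(C)C
A6 | alternative 2 | (3R,6'R)-3-(tert-butyldimethylsilyloxy)-7,8-didehydro-β,ε-carotene | CC1=CCCC(C)(C)[C@H]1/C=C/C(C)=C/C=C/C(C)=C/C=C/C=C(C)/C=C/C=C(\C)C#CC1=C(C)C[C@@H](O[Si](C)(C)C(C)(C)C)CC1(C)C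
A7 | alternative 3 | (2E)-3-methylpent-2-en-4-yn-1-ol | OC/C=C(\C)C#C
A8 | alternative 3 | (2E)-5-[(4R)-4-(tert-butyldimethylsilyloxy)-2,6,6-trimethylcyclohex-1-en-1-yl]-3-methylpent-2-en-4-yn-1-ol | OC/C=C(\C)C#CC1=C(C)C[C@@H](O[Si](C)(C)C(C)(C)C)CC1(C)C
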